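**Retrosynthetic overview**
1. Arene end game: target 36 comes from its tris-MOM ether 35; the formyl and 3-methylbutanoyl groups enter by two directed lithiations of the phloroglucinol ring once the decalin is finished.
2. Ring A adjustment: the C4 stereocentre and the C5=C6 alkene come from a 6β-hydroxy-4-en-3-one by allylic diazene rearrangement; the C3 oxygen is then removed by radical deoxygenation.
3. C16–aryl bond: Negishi coupling of a C16 iodide, which is released from a 1,2-cyclopropyl 3-ketone by iodide attack at C16 with cleavage of C2–C16.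
4. Key disconnection and the feature it answers: in ring A, C1 carries the benzylic carbon C16 cis to the angular C10 methyl (the shielded face, next to quaternary C10), while C2 is a plain CH2. C1–C16 is therefore made together with a temporary C2–C16 bond by C3-hydroxyl-directed cyclopropanation of a 1,4-dien-3β-ol.
5. Ring order: ring B comes from (S)-carvone; ring A is built by auxiliary-controlled Robinson annulation with ethyl vinyl ketone; the temporary cyclopropane is closed in step 6 and opened in step 8; the arene ring is brought in intact.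

Key step: step 6

Assumption (numbering and faces): eudesmane numbering is used throughout (ring A = C1–C5 and C10, ring B = C5–C10, C16 = the carbon joining C1 to the arene); β is the face of the C10 methyl, and every decalin named below carries 10β-methyl and 7α-isopropenyl, so the target is a 1β-arylmethyl-4β-methyl-eudesma-5,11-diene.

**Route**

Step 1
Reactants: 1 (S)-(+)-carvone
Product: 2 (5S)-2-methyl-5-(prop-1-en-2-yl)cyclohexan-1-one (dihydrocarvone; C2 epimers)
Conditions: LiBH(s-Bu)3 (L-Selectride), THF, −78 °C; then H2O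
Reagents that add atoms: none
Why: Conjugate (1,4) hydride reduction of a β-unsubstituted cyclohexenone by a hindered borohydride, which leaves the isopropenyl group alone; C5 is untouched and the C2 epimer mixture is harmless because C2 is enolised in step 2.

Step 2
Reactants: 2 dihydrocarvone; 3 ethyl vinyl ketone
Product: 6 (2S,5S)-2-methyl-2-(3-oxopentyl)-5-(prop-1-en-2-yl)cyclohexan-1-one, via ketimine 4 (not isolated), via adduct imine 5 (not isolated)
Conditions: (R)-1-phenylethylamine, TsOH (cat.), toluene, reflux (−H2O); then 3, THF, 40 °C; then 10% aq AcOH, 25 °C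
Reagents that add atoms: none
Why: Chiral-imine Michael addition (first half of the Robinson annulation), in which the more substituted secondary enamine tautomer of 4 adds to the vinyl ketone through a compact aza-ene-like transition state on the face away from the phenyl group of the auxiliary; this is also the axial approach cis to the equatorial isopropenyl group (matched pair), so quaternary C10 should form with its methyl trans to the isopropenyl group, and hydrolysis returns the amine.

Step 3
Reactants: 6 diketone
Product: 8 (4aS,7S)-1,4a-dimethyl-7-(prop-1-en-2-yl)-4,4a,5,6,7,8-hexahydronaphthalen-2(3H)-one, via ketol 7 (not isolated)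
Conditions: NaOMe, MeOH, 25 → 60 °C
Reagents that add atoms: none
Why: Intramolecular aldol condensation (second half of the Robinson annulation) closes ring A by attack of the ethyl ketone enolate on the ring carbonyl and dehydrates to the tetrasubstituted enone; no stereocentre is touched.

Step 4
Reactants: 8 enone
Product: 9 (4aS,7S)-1,4a-dimethyl-7-(prop-1-en-2-yl)-5,6,7,8-tetrahydronaphthalen-2(4aH)-one
Conditions: DDQ, dioxane, reflux
Reagents that add atoms: none
Why: Quinone dehydrogenation under neutral conditions proceeds through the kinetic 2,4-dienol with hydride loss from C1 and should give the cross-conjugated 1,4-dien-3-one, as with steroidal 4-en-3-ones; C7 and C10 are not affected.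

Step 5
Reactants: 9 dienone
Product: 10 (2S,4aS,7S)-1,4a-dimethyl-7-(prop-1-en-2-yl)-2,4a,5,6,7,8-hexahydronaphthalen-2-ol (eudesma-1,4,11-trien-3β-ol)
Conditions: NaBH4, CeCl3·7H2O, MeOH, −78 → −40 °C; base-washed glassware
Reagents that add atoms: none
Why: Luche 1,2-reduction in which hydride should approach the flat dienone from the face opposite the angular C10 methyl, placing the C3 hydroxyl cis to that methyl; any minor 3α epimer is separated and can be re-oxidised to 9 with MnO2.

Step 6
Reactants: 10 dienol
Product: 12 1β,2β-methanoeudesma-4,11-dien-3β-ol, via zinc alkoxide 11 (not isolated)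
Conditions: Et2Zn (2.2 equiv), CH2Cl2, −20 °C; then CH2I2 (2.2 equiv), −20 → 0 °C; aq NH4Cl
Reagents that add atoms: diiodomethane, ICI
Why: Et2Zn first turns the C3 hydroxyl into ethylzinc alkoxide 11, which binds the carbenoid EtZnCH2I and passes its methylene to the neighbouring C1=C2 bond through the concerted butterfly transition state of the Simmons–Smith reaction; the closest known reaction type is the hydroxyl-directed cyclopropanation of cyclohex-2-enols and steroidal allylic alcohols. The three-membered ring closes in a single [2+1] event in which C1–C16 and C2–C16 form together, so the cis geometry of the alkene becomes the ring fusion. Both new stereocentres, C1 and C2, are fixed by the C3 alkoxide, because delivery is syn to oxygen and therefore on the β face that also carries the C10 methyl, a face an undirected reagent would avoid. The step needs site selectivity for C1=C2 over the second allylic alkene C4=C5 and over the isopropenyl group: C4=C5 is tetrasubstituted and wedged between quaternary C10 and the C4 methyl, and the isopropenyl group has no nearby oxygen and reacts far more slowly than an alkoxide-bound alkene, so a small excess of reagent at low temperature should stop at the mono-adduct. Forming the alkoxide before CH2I2 is added keeps free zinc iodide away from the acid-sensitive bis-allylic alcohol.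

Step 7
Reactants: 12 cyclopropyl carbinol
Product: 13 1β,2β-methanoeudesma-4,11-dien-3-one
Conditions: Dess–Martin periodinane, NaHCO3, CH2Cl2, 0 → 25 °C
Reagents that add atoms: none
Why: Dess–Martin oxidation of a secondary allylic cyclopropyl carbinol under buffered conditions avoids the cyclopropylcarbinyl cation and leaves C1 and C2 unchanged.

Step 8
Reactants: 13 cyclopropyl enone
Product: 15 1β-(iodomethyl)eudesma-4,11-dien-3-one, via silyl dienol ether 14 (not isolated)
Conditions: TMSCl, NaI, MeCN, −20 → 0 °C; then aq NaHCO3, Na2S2O3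
Reagents that add atoms: sodium iodide, [Na+].[I-]
Why: Homoconjugate ring opening of a cyclopropyl ketone by iodotrimethylsilane made in the flask: O-silylation activates the ring and iodide attacks the unhindered methylene C16 in an SN2 manner, cleaving C2–C16 (the bond aligned with the carbonyl π system, whereas the ring-fusion bond C1–C2 is nearly orthogonal and C1 is neopentyl-like); hydrolysis of 14 returns the enone with C2 as CH2 and C1 unchanged, and the short contact time at low temperature protects the isopropenyl group.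

Step 9
Reactants: 16 phloroglucinol
Product: 17 1,3,5-tris(methoxymethoxy)benzene
Conditions: MOMCl, i-Pr2NEt, CH2Cl2, 0 → 25 °C
Reagents that add atoms: chloromethyl methyl ether, COCCl
Why: Williamson-type O-alkylation of the three phenolic oxygens by a hard alkoxymethyl chloride gives the tris-acetal, which later directs lithiation and comes off under mild acid.

Step 10
Reactants: 15 iodide; 17 tris-MOM arene
Product: 20 1β-[2,4,6-tris(methoxymethoxy)benzyl]eudesma-4,11-dien-3-one, via aryllithium 18 (not isolated), via arylzinc bromide 19 (not isolated)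
Conditions: 17, n-BuLi, THF, 0 °C; ZnBr2, 0 → 25 °C; then 15, Ni(acac)2 (10 mol %), 4-(trifluoromethyl)styrene, THF/NMP, −15 → 25 °C
Reagents that add atoms: none
Why: Directed ortho-lithiation between two OMOM groups, transmetallation to zinc and nickel-catalysed Negishi coupling of the arylzinc halide with a primary alkyl iodide (the electron-poor styrene speeds reductive elimination); the radical-type activation of the C–I bond is little affected by the β-branching at C1, the organozinc does not touch the hindered enone, and C1 is not involved.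

Step 11
Reactants: 20 enone
Product: 21 3-(tert-butyldimethylsilyloxy)-1β-[2,4,6-tris(methoxymethoxy)benzyl]eudesma-3,5,11-triene
Conditions: TBSOTf, Et3N (excess), CH2Cl2, −78 → 0 °C
Reagents that add atoms: tert-butyldimethylsilyl trifluoromethanesulfonate, CC(C)(C)[Si](C)(C)OS(=O)(=O)C(F)(F)F
Why: Soft enolisation (silyl triflate with amine) removes the axial γ-hydrogen at C6 from the O-silylated enone and should give the through-conjugated 3,5-dienol silyl ether, as with steroidal 4-en-3-ones; the excess amine keeps the aryl MOM ethers intact.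

Step 12
Reactants: 21 dienol silyl ether
Product: 22 6β-hydroxy-1β-[2,4,6-tris(methoxymethoxy)benzyl]eudesma-4,11-dien-3-one
Conditions: mCPBA (1.05 equiv), NaHCO3, CH2Cl2, −20 °C; aq Na2S2O3
Reagents that add atoms: 3-chloroperbenzoic acid, OOC(=O)c1cccc(Cl)c1
Why: Vinylogous Rubottom oxidation in which the peracid attacks the terminal C5=C6 bond of the dienol ether at C6 axially on the β face, anti to the pseudo-axial 7α-isopropenyl group (the usual 6β preference of steroidal 3,5-dienol ethers); epoxide opening and loss of silyl give the γ-hydroxy enone, and the silyl dienol ether is far more nucleophilic than the isopropenyl group or the arene.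

Step 13
Reactants: 22 hydroxy enone
Product: 25 4β-methyl-1β-[2,4,6-tris(methoxymethoxy)benzyl]eudesma-5,11-dien-3-one, via sulfonylhydrazine 23 (not isolated), via allylic diazene 24 (not isolated)
Conditions: 2-nitrobenzenesulfonylhydrazide (NBSH), PPh3, DEAD, THF, −30 °C; then 23 °C
Reagents that add atoms: none
Why: Reductive 1,3-transposition of an allylic alcohol through an allylic diazene: Mitsunobu displacement of the 6β-hydroxyl by NBSH with inversion puts nitrogen on the α face (23), loss of 2-nitrobenzenesulfinic acid gives diazene 24, and retro-ene loss of N2 moves hydrogen from nitrogen to C4 on the same α face while the alkene shifts to C5=C6, so C4 is set with its methyl β (cis to the C10 methyl).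

Step 14
Reactants: 25 β,γ-unsaturated ketone (used crude)
Product: 26 4β-methyl-1β-[2,4,6-tris(methoxymethoxy)benzyl]eudesma-5,11-dien-3β-ol
Conditions: NaBH4, MeOH/THF, −20 → 0 °C
Reagents that add atoms: none
Why: Borohydride reduction of the non-conjugated ketone at low temperature removes the carbonyl before C4 can epimerise or the alkene can move back into conjugation; axial hydride attack should give mainly the 3β-alcohol, and either C3 epimer serves because C3 is deoxygenated in step 16.

Step 15
Reactants: 26 alcohol
Product: 27 O-{4β-methyl-1β-[2,4,6-tris(methoxymethoxy)benzyl]eudesma-5,11-dien-3β-yl} 1H-imidazole-1-carbothioate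
Conditions: 1,1'-thiocarbonyldiimidazole, DMAP (cat.), toluene, 80 °C
Reagents that add atoms: 1,1'-thiocarbonyldiimidazole, S=C(n1ccnc1)n1ccnc1
Why: Acyl transfer to the secondary alcohol gives the thiocarbonyl derivative needed for Barton–McCombie deoxygenation under neutral conditions that the alkenes and MOM ethers tolerate.

Step 16
Reactants: 27 thiocarbonylimidazolide
Product: 28 4β-methyl-1β-[2,4,6-tris(methoxymethoxy)benzyl]eudesma-5,11-diene
Conditions: Bu3SnH, AIBN (cat.), toluene, 100 °C
Reagents that add atoms: none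
Why: Barton–McCombie radical deoxygenation, in which the stannyl radical adds to sulfur, the C3–O bond fragments and the secondary C3 radical takes hydrogen from the tin hydride faster than it can add to the remote alkenes; no stereocentre is formed or touched.

Step 17
Reactants: 28 arene
Product: 30 3-{[4β-methyleudesma-5,11-dien-1β-yl]methyl}-2,4,6-tris(methoxymethoxy)benzaldehyde, via aryllithium 29 (not isolated)
Conditions: n-BuLi, THF, 0 °C; DMF, 0 → 25 °C; aq NH4Cl
Reagents that add atoms: N,N-dimethylformamide, CN(C)C=O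
Why: Directed ortho-lithiation at one of the two equivalent ring positions flanked by two OMOM groups, followed by formylation with DMF; without a diamine additive at 0 °C the doubly activated aryl C–H should be removed well before any allylic C–H.

Step 18
Reactants: 31 3-methylbutanoyl chloride
Product: 32 N-methoxy-N,3-dimethylbutanamide
Conditions: MeNHOMe·HCl, pyridine, CH2Cl2, 0 → 25 °C
Reagents that add atoms: N,O-dimethylhydroxylamine hydrochloride, CNOC.Cl
Why: Acylation of the hydroxylamine by the acid chloride gives the N-methoxy-N-methylamide (Weinreb amide), an acyl donor that stops at the ketone stage.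

Step 19
Reactants: 30 aldehyde; 32 amide
Product: 35 3-{[4β-methyleudesma-5,11-dien-1β-yl]methyl}-2,4,6-tris(methoxymethoxy)-5-(3-methylbutanoyl)benzaldehyde, via amino alkoxide 33 (not isolated), via lithiated amino alkoxide 34 (not isolated)
Conditions: LiN(Me)CH2CH2NMe2 (from the amine and n-BuLi), THF, −20 °C; n-BuLi, −20 → 0 °C; 32 (excess), −78 → 0 °C; aq NH4Cl
Reagents that add atoms: none
Why: In situ protection of the aldehyde as its lithium α-amino alkoxide 33 allows directed lithiation of the last ring position (between two OMOM groups), and the aryllithium acylates the N-methoxy-N-methylamide through a chelated tetrahedral adduct that cannot add a second time; aqueous work-up releases both carbonyl groups.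

Step 20
Reactants: 35 tris-MOM ether
Product: 36 CNP0564915.1 (target)
Conditions: 2 M HCl, MeOH/THF, 25 °C
Reagents that add atoms: none
Why: Acid-catalysed acetal exchange removes the three aryl MOM ethers, each of which sits ortho to a carbonyl group and is therefore labile, under dilute methanolic acid at room temperature that isolated trisubstituted and 1,1-disubstituted alkenes should tolerate; no stereocentre is affected.

**Compound list**
1 | (S)-(+)-carvone | C=C(C)[C@@H]1CC(=O)C(C)=CC1 | starting material
2 | (5S)-2-methyl-5-(prop-1-en-2-yl)cyclohexan-1-one (dihydrocarvone, C2 epimer mixture) | C=C(C)[C@@H]1CC(=O)C(C)CC1 | intermediate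
3 | ethyl vinyl ketone (pent-1-en-3-one) | C=CC(=O)CC | starting material
4 | N-[(R)-1-phenylethyl] ketimine of 2 (not isolated) | C=C(C)[C@@H]1CC(=N[C@H](C)c2ccccc2)C(C)CC1 | intermediate
5 | N-[(R)-1-phenylethyl] ketimine of 6 at the ring carbonyl (not isolated) | C=C(C)[C@@H]1CC(=N[C@H](C)c2ccccc2)[C@](C)(CCC(=O)CC)CC1 | intermediate
6 | (2S,5S)-2-methyl-2-(3-oxopentyl)-5-(prop-1-en-2-yl)cyclohexan-1-one | C=C(C)[C@@H]1CC(=O)[C@](C)(CCC(=O)CC)CC1 | intermediate
7 | 5-hydroxyeudesm-11-en-3-one ketol, C4 and C5 unassigned (not isolated) | C=C(C)[C@@H]1CC2(O)C(C)C(=O)CC[C@]2(C)CC1 | intermediate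
8 | (4aS,7S)-1,4a-dimethyl-7-(prop-1-en-2-yl)-4,4a,5,6,7,8-hexahydronaphthalen-2(3H)-one (eudesma-4,11-dien-3-one) | C=C(C)[C@@H]1CC2=C(C)C(=O)CC[C@]2(C)CC1 | intermediate
9 | (4aS,7S)-1,4a-dimethyl-7-(prop-1-en-2-yl)-5,6,7,8-tetrahydronaphthalen-2(4aH)-one (eudesma-1,4,11-trien-3-one) | C=C(C)[C@@H]1CC2=C(C)C(=O)C=C[C@]2(C)CC1 | intermediate
10 | (2S,4aS,7S)-1,4a-dimethyl-7-(prop-1-en-2-yl)-2,4a,5,6,7,8-hexahydronaphthalen-2-ol (eudesma-1,4,11-trien-3β-ol) | C=C(C)[C@@H]1CC2=C(C)[C@@H](O)C=C[C@]2(C)CC1 | intermediate
11 | ethylzinc alkoxide of 10 (not isolated) | C=C(C)[C@@H]1CC2=C(C)[C@@H](O[Zn]CC)C=C[C@]2(C)CC1 | intermediate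
12 | 1β,2β-methanoeudesma-4,11-dien-3β-ol | C=C(C)[C@@H]1CC2=C(C)[C@@H](O)[C@H]3C[C@H]3[C@]2(C)CC1 | intermediate
13 | 1β,2β-methanoeudesma-4,11-dien-3-one | C=C(C)[C@@H]1CC2=C(C)C(=O)[C@H]3C[C@H]3[C@]2(C)CC1 | intermediate
14 | 1β-(iodomethyl)-3-(trimethylsilyloxy)eudesma-2,4,11-triene (not isolated) | C=C(C)[C@@H]1CC2=C(C)C(O[Si](C)(C)C)=C[C@@H](CI)[C@]2(C)CC1 | intermediate
15 | 1β-(iodomethyl)eudesma-4,11-dien-3-one | C=C(C)[C@@H]1CC2=C(C)C(=O)C[C@@H](CI)[C@]2(C)CC1 | intermediate
16 | phloroglucinol (benzene-1,3,5-triol) | Oc1cc(O)cc(O)c1 | starting material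
17 | 1,3,5-tris(methoxymethoxy)benzene | COCOc1cc(OCOC)cc(OCOC)c1 | intermediate
18 | [2,4,6-tris(methoxymethoxy)phenyl]lithium (not isolated) | COCOc1cc(OCOC)c([Li])c(OCOC)c1 | intermediate
19 | [2,4,6-tris(methoxymethoxy)phenyl]zinc bromide (not isolated) | COCOc1cc(OCOC)c([Zn]Br)c(OCOC)c1 | intermediate
20 | 1β-[2,4,6-tris(methoxymethoxy)benzyl]eudesma-4,11-dien-3-one | C=C(C)[C@@H]1CC2=C(C)C(=O)C[C@@H](Cc3c(OCOC)cc(OCOC)cc3OCOC)[C@]2(C)CC1 | intermediate
21 | 3-(tert-butyldimethylsilyloxy)-1β-[2,4,6-tris(methoxymethoxy)benzyl]eudesma-3,5,11-triene | C=C(C)[C@@H]1C=C2C(C)=C(O[Si](C)(C)C(C)(C)C)C[C@@H](Cc3c(OCOC)cc(OCOC)cc3OCOC)[C@]2(C)CC1 | intermediate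
22 | 6β-hydroxy-1β-[2,4,6-tris(methoxymethoxy)benzyl]eudesma-4,11-dien-3-one | C=C(C)[C@@H]1[C@@H](O)C2=C(C)C(=O)C[C@@H](Cc3c(OCOC)cc(OCOC)cc3OCOC)[C@]2(C)CC1 | intermediate
23 | 6α-[1-(2-nitrophenylsulfonyl)hydrazin-1-yl]-1β-[2,4,6-tris(methoxymethoxy)benzyl]eudesma-4,11-dien-3-one (not isolated) | C=C(C)[C@@H]1[C@H](N(N)S(=O)(=O)c4ccccc4[N+](=O)[O-])C2=C(C)C(=O)C[C@@H](Cc3c(OCOC)cc(OCOC)cc3OCOC)[C@]2(C)CC1 | intermediate
24 | 6α-diazenyl-1β-[2,4,6-tris(methoxymethoxy)benzyl]eudesma-4,11-dien-3-one (not isolated) | C=C(C)[C@@H]1[C@H](N=N)C2=C(C)C(=O)C[C@@H](Cc3c(OCOC)cc(OCOC)cc3OCOC)[C@]2(C)CC1 | intermediate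
25 | 4β-methyl-1β-[2,4,6-tris(methoxymethoxy)benzyl]eudesma-5,11-dien-3-one | C=C(C)[C@@H]1C=C2[C@@H](C)C(=O)C[C@@H](Cc3c(OCOC)cc(OCOC)cc3OCOC)[C@]2(C)CC1 | intermediate
26 | 4β-methyl-1β-[2,4,6-tris(methoxymethoxy)benzyl]eudesma-5,11-dien-3β-ol | C=C(C)[C@@H]1C=C2[C@@H](C)[C@@H](O)C[C@@H](Cc3c(OCOC)cc(OCOC)cc3OCOC)[C@]2(C)CC1 | intermediate
27 | O-(3β-yl) 1H-imidazole-1-carbothioate of 26 | C=C(C)[C@@H]1C=C2[C@@H](C)[C@@H](OC(=S)n4ccnc4)C[C@@H](Cc3c(OCOC)cc(OCOC)cc3OCOC)[C@]2(C)CC1 | intermediate
28 | 4β-methyl-1β-[2,4,6-tris(methoxymethoxy)benzyl]eudesma-5,11-diene | C=C(C)[C@@H]1C=C2[C@@H](C)CC[C@@H](Cc3c(OCOC)cc(OCOC)cc3OCOC)[C@]2(C)CC1 | intermediate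
29 | aryllithium of 28, lithium between two OMOM groups (not isolated) | C=C(C)[C@@H]1C=C2[C@@H](C)CC[C@@H](Cc3c(OCOC)c([Li])c(OCOC)cc3OCOC)[C@]2(C)CC1 | intermediate
30 | 3-{[4β-methyleudesma-5,11-dien-1β-yl]methyl}-2,4,6-tris(methoxymethoxy)benzaldehyde | C=C(C)[C@@H]1C=C2[C@@H](C)CC[C@@H](Cc3c(OCOC)c(C=O)c(OCOC)cc3OCOC)[C@]2(C)CC1 | intermediate
31 | 3-methylbutanoyl chloride | CC(C)CC(=O)Cl | starting material
32 | N-methoxy-N,3-dimethylbutanamide | CC(C)CC(=O)N(C)OC | intermediate
33 | lithium α-amino alkoxide of 30 with N,N,N'-trimethylethylenediamide (not isolated) | C=C(C)[C@@H]1C=C2[C@@H](C)CC[C@@H](Cc3c(OCOC)c(C(O[Li])N(C)CCN(C)C)c(OCOC)cc3OCOC)[C@]2(C)CC1 | intermediate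
34 | ring-lithiated 33 (not isolated) | C=C(C)[C@@H]1C=C2[C@@H](C)CC[C@@H](Cc3c(OCOC)c(C(O[Li])N(C)CCN(C)C)c(OCOC)c([Li])c3OCOC)[C@]2(C)CC1 | intermediate
35 | 3-{[4β-methyleudesma-5,11-dien-1β-yl]methyl}-2,4,6-tris(methoxymethoxy)-5-(3-methylbutanoyl)benzaldehyde | C=C(C)[C@@H]1C=C2[C@@H](C)CC[C@@H](Cc3c(OCOC)c(C=O)c(OCOC)c(C(=O)CC(C)C)c3OCOC)[C@]2(C)CC1 | intermediate
36 | CNP0564915.1, 2,4,6-trihydroxy-3-(3-methylbutanoyl)-5-{[4β-methyleudesma-5,11-dien-1β-yl]methyl}benzaldehyde | C=C(C)[C@@H]1C=C2[C@@H](C)CC[C@@H](Cc3c(O)c(C=O)c(O)c(C(=O)CC(C)C)c3O)[C@]2(C)CC1 | target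

**Step count and risks**

Total step count: 20. Longest linear sequence: 18 steps (steps 1–8, 10–17, 19 and 20, from (S)-carvone).

Steps most likely to fail:

1. Step 13. The Mitsunobu substitution has to occur at an axial carbinol whose entering face is crowded by the axial 7α-isopropenyl group, at the low temperature that NBSH requires. Slow substitution would let the reagent decompose or the activated alcohol eliminate, and the β,γ-unsaturated ketone product could slip back into conjugation with loss of the new C4 centre. The fallback replaces nitrogen delivery by palladium–formate hydrogenolysis and keeps C3 at the alcohol level. Setting out from 22, Luche reduction (NaBH4, CeCl3·7H2O, MeOH) should give the 3β,6β-diol F1. The less hindered C3 hydroxyl is silylated (TBSCl, imidazole, DMF, 0 °C) to the 3-O-silyl ether F2, and the C6 hydroxyl is converted with methyl chloroformate and pyridine into the 6β-methyl carbonate F3. With Pd(OAc)2, PBu3 and HCO2H/Et3N in dioxane, zerovalent palladium ionises the axial carbonate from the α face, and the hydride formed from formate is passed on that face to the more substituted allyl terminus C4, giving the 5-ene silyl ether F4 with 4β-methyl. Bu4NF then frees the alcohol, and the route is rejoined at 26.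

2. Step 10. Transfer of the di-ortho-substituted aryl group to nickel and capture of the β-branched primary alkyl radical may both be slow, so that reduction of the C–I bond, homocoupling of the arylzinc or base-induced re-closure to the cyclopropyl ketone takes over. The fallback reverses the polarity of the coupling. Setting out from 15, zinc insertion (Zn dust, LiCl, THF, 25–40 °C) should give the alkylzinc iodide F5, which tolerates the enone. It is coupled with 2-iodo-1,3,5-tris(methoxymethoxy)benzene F6 (from 17 by n-BuLi, then I2) under Pd(OAc)2 and SPhos in THF, a well-precedented alkylzinc–aryl halide Negishi coupling, and the route is rejoined at 20.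

3. Step 19. Masking of the aldehyde may be incomplete, or lithiation may stray to allylic or benzylic C–H bonds, leading to butyl addition at the formyl group or to mixtures; excess n-BuLi also consumes the amide. The fallback brings in the acyl group at the alcohol oxidation level, so that no carbonyl is present during either lithiation. Setting out from 28, lithiation (n-BuLi, THF, 0 °C) and addition of 3-methylbutanal give the benzylic alcohol F7. A second lithiation of its lithium alkoxide (n-BuLi, 2.5 equiv) followed by DMF gives the hydroxy aldehyde F8. Dess–Martin oxidation of the secondary benzylic alcohol then rejoins the route at 35.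

**Further compounds**
F1 | step 13 | 1β-[2,4,6-tris(methoxymethoxy)benzyl]eudesma-4,11-diene-3β,6β-diol | C=C(C)[C@@H]1[C@@H](O)C2=C(C)[C@@H](O)C[C@@H](Cc3c(OCOC)cc(OCOC)cc3OCOC)[C@]2(C)CC1
F2 | step 13 | 3β-(tert-butyldimethylsilyloxy)-1β-[2,4,6-tris(methoxymethoxy)benzyl]eudesma-4,11-dien-6β-ol | C=C(C)[C@@H]1[C@@H](O)C2=C(C)[C@@H](O[Si](C)(C)C(C)(C)C)C[C@@H](Cc3c(OCOC)cc(OCOC)cc3OCOC)[C@]2(C)CC1
F3 | step 13 | methyl carbonate of F2 at the 6β-oxygen | C=C(C)[C@@H]1[C@@H](OC(=O)OC)C2=C(C)[C@@H](O[Si](C)(C)C(C)(C)C)C[C@@H](Cc3c(OCOC)cc(OCOC)cc3OCOC)[C@]2(C)CC1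
F4 | step 13 | 3β-(tert-butyldimethylsilyloxy)-4β-methyl-1β-[2,4,6-tris(methoxymethoxy)benzyl]eudesma-5,11-diene | C=C(C)[C@@H]1C=C2[C@@H](C)[C@@H](O[Si](C)(C)C(C)(C)C)C[C@@H](Cc3c(OCOC)cc(OCOC)cc3OCOC)[C@]2(C)CC1
F5 | step 10 | [(3-oxoeudesma-4,11-dien-1β-yl)methyl]zinc iodide | C=C(C)[C@@H]1CC2=C(C)C(=O)C[C@@H](C[Zn]I)[C@]2(C)CC1
F6 | step 10 | 2-iodo-1,3,5-tris(methoxymethoxy)benzene | COCOc1cc(OCOC)c(I)c(OCOC)c1
F7 | step 19 | 1-{3-[(4β-methyleudesma-5,11-dien-1β-yl)methyl]-2,4,6-tris(methoxymethoxy)phenyl}-3-methylbutan-1-ol (carbinol epimers) | C=C(C)[C@@H]1C=C2[C@@H](C)CC[C@@H](Cc3c(OCOC)cc(OCOC)c(C(O)CC(C)C)c3OCOC)[C@]2(C)CC1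
F8 | step 19 | 3-(1-hydroxy-3-methylbutyl)-5-[(4β-methyleudesma-5,11-dien-1β-yl)methyl]-2,4,6-tris(methoxymethoxy)benzaldehyde (carbinol epimers) | C=C(C)[C@@H]1C=C2[C@@H](C)CC[C@@H](Cc3c(OCOC)c(C=O)c(OCOC)c(C(O)CC(C)C)c3OCOC)[C@]2(C)CC1
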